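## Structural features

Remangiflavanone A is a 5,7,4'-trihydroxyflavanone. A phloroglucinol-type ring A is fused through C4a and C8a to the dihydropyranone ring C (O1, C2, C3, C4=O), and C2 carries the 4-hydroxyphenyl ring B. C8 of ring A bears a ten-carbon chain, CH2–CH(isopropenyl)–CH2CH2–C(CH3)=CH2, attached through its C1'' methylene. The two stereocentres, C2 (S) and C2'' (R), are five bonds apart (C2–O1–C8a–C8–C1''–C2''), so neither can control the other and each must be set on its own. The fragile elements are: the benzylic aryl ether C2–O1 beta to the C4 ketone, which opens to a chalcone under base and so racemises C2; the two 1,1-disubstituted alkenes, which are prone to Markovnikov addition under acid, to cyclisation onto the neighbouring C7 hydroxyl and to intramolecular radical addition; and the oxidation-sensitive free phloroglucinol ring. The real difficulty is regiochemical and stereochemical at once. C8 lies between two oxygenated carbons (C7 and C8a) and C4a between two others (C5 and C8a), so ring A must be desymmetrised so that O1 sits on the carbon common to both. A branched sp3 chain without allylic or benzylic activation must be attached to a hindered, electron-rich ring carbon, and C2 must be made and kept enantiopure. The key step exploits that O1 is the only ring A oxygen that is an ether: C8a can carry a leaving group and the O1–C8a bond can be made from the C2 carbinol oxygen, so the C2–O bond, and with it the C2 configuration, is never broken.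

## Logic of the disconnections

23 back to 22 and 22 back to 21: no skeletal bond is cut. The three phenols are traced to MOM ethers and the C4 ketone to a carbinol. The reason is that a flavanone opens to a chalcone under base, so every basic operation is placed before the ketone exists and the last step uses acid only. The gain is a ring C precursor without a carbonyl group. The demand is a base-free oxidation that spares the alkenes (step 15) and a deprotection mild enough for the isopropenyl groups (step 16).

21 back to 20 and 20 back to 19: first the O4–Si bond (a protecting-group change), then the strategic cut O1–C8a. Cutting here removes ring C and turns C2 into an ordinary secondary benzylic alcohol, and the ring oxygen is supplied by that carbinol, so the configuration is carried through the closure. The gain is an acyclic 1,3-dioxygenated chain on a hexasubstituted arene. The demand is a C–O reductive elimination at a hindered, electron-rich aryl triflate that outruns beta-hydride elimination. This is why the C4 oxygen of 19 is silylated: a free benzylic hydroxyl ortho to the aryl–palladium bond could chelate the metal, reduce it by internal hydride transfer, or accept the triflyl group.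

19 back to 18: the C2–H bond. C2 becomes a para-alkoxyaryl ketone, an unhindered substrate for catalyst-controlled reduction. The gain is the loss of the only stereocentre of this half. The demand is that the catalyst overrides the remote, uncontrolled C4 centre in both epimers.

18 back to 17, and 17 back to 13 and 15 (through 16): the O–Si bond and then C3–C4, an aldol bond. Cutting C3–C4 separates ring B with C2 and C3 from ring A with C4 and places the carbonyl that must be reduced on the unhindered side. The gain is two simple aromatic carbonyl compounds. The demand is a cold, kinetically controlled addition to a di-ortho-substituted aldehyde next to a triflate, with no retro-aldol reaction or dehydration.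

13 back to 11 and 7 (through 12): the sp2–sp3 bond C8–C1''. The chain is not allylic or benzylic at C1'', so only a cross-coupling will make this bond. The gain is a chiral-pool alkyl iodide and an achiral arene. The demand is selective reaction at C–I in the presence of C–OTf and an aldehyde, with no beta-hydride elimination.

11 back to 10, 9 and 8: the O8a–S bond, the C8–I bond and two O–CH2 bonds. In 9 the aldehyde hydrogen bond leaves exactly one phenol free, the one next to the formyl carbon (the future C4a). Iodination ortho to that phenol marks C8, and triflation turns the phenol into the leaving group. The oxygen that becomes O1 is therefore, by construction, the one lying between the chain carbon and C4a. The demand is that iodination prefers C3 of 9 over C5.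

7 back to 5 (through 6), 5 back to 4, 4 back to 3 and 3 back to 1 (through 2): the C1''–CO2H bond, the terminal C=CH2 bond and the C1–C2 ring bond of the limonene skeleton. Ring cleavage of 1 gives a chain that is one carbon too long at the aldehyde end and one carbon short at the ketone end, and the decarboxylation and the methylenation correct both. The gain is that the chain stereocentre comes from the chiral pool. The demand is that the primary radical of the decarboxylation is trapped faster than it can add to either alkene.

15 back to 14: one O–CH2 bond, so that the ring B phenol survives enolate formation and is released in the final step with the others.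

## Other disconnections considered

Alternative 1: The cut is the side-chain bond C1''–C2'', with an O–C(=O) lactone bond as a temporary tether. In the forward sense acyl oxazolidinone A2 would be deprotonated with NaN(SiMe3)2 and O-Boc salicyl alcohol A3 unmasked in the same flask to ortho-quinone methide A4. Conjugate addition of the Z-enolate, from the face opposite the benzyl group, would form C1''–C2'', and the released phenoxide would expel the auxiliary to give dihydrocoumarin A1.
- In favour: the chain stereocentre is made by well-understood auxiliary control in a polar reaction, with no radical and no terpene degradation. The lactone also singles out one of the two oxygens ortho to the chain, which is the ring A differentiation that the chosen plan must win by a regioselective iodination (step 6). On that point the alternative is the better.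
- Against: the lactone carbonyl must still become the isopropenyl group, through a ketone-level stage in which the adjacent stereocentre is enolisable. A4 is highly electrophilic and prone to oligomerise. The step does nothing for ring C or C2.
- Comparison: on structure it solves the chain and ring A only, whereas the chosen key step closes ring C. On mechanism it is cleaner than step 4 (no radical clock) but carries an epimerisation risk that the chiral-pool chain does not. On step economy it is expected to be longer, because the stereocentre that limonene supplies is paid for with auxiliary attachment, carbonyl-to-alkene conversion and phenol unmasking.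

Alternative 2: The cut removes three ring A bonds (C8–C8a, C6–C7 and C4a–C8a). Ring A would be assembled from siloxyalkyne A6 and 3-ethoxycyclobutenone A7. On heating in toluene, A7 would open to a vinylketene, add [2+2] to the alkyne, open again and close by 6π electrocyclisation, giving phenol A5 after tautomerisation (a Danheiser-type benzannulation).
- In favour: ring A arrives with three different oxygens (free hydroxyl at C8a, silyl ether at C7, ethyl ether at C5) and the chain already at C8, so the regiochemistry follows from connectivity. A6 would derive from acid 5 by ynolate homologation, the carboxyl carbon becoming C8, so no decarboxylation and no radical are needed. On both points the alternative is the better.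
- Against: A6 needs strongly basic ynolate chemistry and is sensitive to hydrolysis. Prolonged heating generates ketenes in a molecule with two 1,1-disubstituted alkenes. The C5 oxygen arrives as an ethyl ether, whose removal at the end calls for a boron trihalide, which is hard to reconcile with the isopropenyl groups and the C2–O1 bond. Ring C and C2 remain unsolved.
- Comparison: on structure it is superior for ring A and silent on ring C. On mechanism it is a pericyclic cascade with built-in regiocontrol, against an aromatic substitution plus a cross-coupling. The source of chain chirality is the same (equal). The step count to a ring A piece ready for C4a functionalisation is comparable, but the endgame is poorer.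

Alternative 3: The cut is the acyl–aryl bond C4–C4a. Aryl ether acid A9 would be converted under neutral conditions to acid chloride A10 with 1-chloro-N,N,2-trimethylprop-1-en-1-amine and 2,6-di-tert-butylpyridine, and the acyl carbon would attack C4a, the only free position ortho to O1, to give flavanone A8.
- In favour: ring C closes directly at the ketone oxidation level, with no C4 redox detour and no spectator stereocentre. Here the alternative is the better, since the chosen plan spends a silylation, a desilylation and an oxidation on C4. Electrophilic attack on a phloroglucinol-type ring is also intrinsically easier than oxidative addition into a hindered electron-rich triflate (better). The regiochemistry of closure is as secure as in the chosen plan (equal), and no transition metal is needed.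
- Against: the C2–O1 bond must be made beforehand by intermolecular displacement at the benzylic C2 with a hindered phenol, a step prone to ionisation. A10 could lose the phenoxide by elimination to a cinnamoyl species, which would cleave the ether or racemise C2. Three different protecting groups need three removals, and the ethyl ether is the same liability as in Alternative 2.
- Comparison: the chosen plan creates C2 by catalyst-controlled ketone reduction and never breaks its C–O bond, so stereochemical security favours it. Step economy before the endgame is about equal; after it the alternative is worse.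

Key step: step 13

Remarks on the chemistry:
- C4 becomes the ketone, so its configuration is deliberately not controlled. Compounds 17 to 21 are pairs of C4 epimers. The (1S,3S) member of 19 has the anti arrangement, C=C(C)CC[C@H](Cc1c(OCOC)cc(OCOC)c([C@@H](O[Si](C)(C)C(C)(C)C)C[C@H](O)c2ccc(OCOC)cc2)c1OS(=O)(=O)C(F)(F)F)C(=C)C, and leads to the 2,4-cis (2S,4S) member of 21, C=C(C)CC[C@H](Cc1c(OCOC)cc(OCOC)c2c1O[C@H](c1ccc(OCOC)cc1)C[C@@H]2O)C(=C)C.
- Both O7 and O8a are ortho to C8. C8a is unique only in being ortho to C8 and C4a at once, and the route secures this by iodinating ortho to the single free phenol of 9.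
- Commercial (+)-limonene oxide (cis/trans) is assumed as starting material; it is one epoxidation away from (R)-(+)-limonene.
- A direct radical decarboxylative arylation is avoided because the primary radical carries both a homoallyl and a 5-methylhex-5-enyl clock. The radical is instead quenched by fast iodine transfer, and the C–C bond is made by two-electron cross-coupling.
- "(2R)-chain" stands for the (2R)-5-methyl-2-(prop-1-en-2-yl)hex-5-en-1-yl group.

## Route

Step 1
Reactants: 1 (4R)-limonene 1,2-oxide (cis/trans mixture)
Product: 3 (3R)-6-oxo-3-(prop-1-en-2-yl)heptanal, via limonene-1,2-diol 2 (not isolated)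
Conditions: H5IO6, THF/H2O, 0 °C to rt
Reagents that add atoms: water, O
Why: Acid-catalysed epoxide hydrolysis to the vicinal diol followed by Malaprade glycol cleavage; both epoxide diastereomers converge on one keto aldehyde, and the limonene stereocentre, beta to the new aldehyde and not enolisable, is carried over unchanged.

Step 2
Reactants: 3 (3R)-6-oxo-3-(prop-1-en-2-yl)heptanal
Product: 4 (3R)-6-oxo-3-(prop-1-en-2-yl)heptanoic acid
Conditions: NaClO2, NaH2PO4, 2-methyl-2-butene, t-BuOH/H2O, 0 °C to rt
Reagents that add atoms: sodium chlorite, [Na+].[O-]Cl=O
Why: Pinnick oxidation: chlorous acid oxidises only the aldehyde, the ketone and the isopropenyl group are inert, and 2-methyl-2-butene scavenges the hypochlorous acid that could otherwise attack the alkene.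

Step 3
Reactants: 4 (3R)-6-oxo-3-(prop-1-en-2-yl)heptanoic acid
Product: 5 (3R)-6-methyl-3-(prop-1-en-2-yl)hept-6-enoic acid
Conditions: Ph3PCH3Br, KOt-Bu (3 equiv each), THF, 0 °C to rt; aq. HCl work-up
Reagents that add atoms: methyltriphenylphosphonium bromide, C[P+](c1ccccc1)(c1ccccc1)c1ccccc1.[Br-]
Why: Wittig methylenation of the methyl ketone; the first equivalent of ylide only deprotonates the acid, whose carboxylate is not attacked, and the stereocentre is alpha to neither carbonyl, so it cannot epimerise.

Step 4
Reactants: 5 (3R)-6-methyl-3-(prop-1-en-2-yl)hept-6-enoic acid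
Product: 7 (3S)-3-(iodomethyl)-2,6-dimethylhepta-1,6-diene, via Barton ester 6 (not isolated)
Conditions: 1-hydroxypyridine-2(1H)-thione, DCC, DMAP (cat.), CH2Cl2, rt, dark; then CHI3, hν (tungsten lamp), rt
Reagents that add atoms: iodoform, IC(I)I (the non-isolated ester 6 also carries 1-hydroxypyridine-2(1H)-thione, ON1C=CC=CC1=S)
Why: Barton decarboxylative iodination: the thiohydroxamate ester fragments under visible light to CO2 and the primary radical, which should abstract iodine from iodoform far faster than it can add to either alkene (3-exo or 5-exo/6-endo), so the chain loses one carbon without rearrangement. The stereocentre is untouched; its descriptor changes from R to S only because CH2I outranks isopropenyl.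

Step 5
Reactants: 8 2,4,6-trihydroxybenzaldehyde
Product: 9 2-hydroxy-4,6-bis(methoxymethoxy)benzaldehyde
Conditions: MOMCl (2.1 equiv), i-Pr2NEt, CH2Cl2, 0 °C to rt
Reagents that add atoms: chloromethyl methyl ether, COCCl
Why: Williamson-type O-alkylation; the para and one ortho hydroxyl react, while the remaining ortho hydroxyl is deactivated by its hydrogen bond to the aldehyde, the standard desymmetrisation of 2,4,6-trihydroxyaryl carbonyl compounds.

Step 6
Reactants: 9 2-hydroxy-4,6-bis(methoxymethoxy)benzaldehyde
Product: 10 2-hydroxy-3-iodo-4,6-bis(methoxymethoxy)benzaldehyde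
Conditions: NIS (1.05 equiv), DMF, 0 °C to rt, dark
Reagents that add atoms: N-iodosuccinimide, O=C1CCC(=O)N1I
Why: Electrophilic aromatic iodination; C3, ortho to the free chelated phenol and flanked by a small hydroxyl, is expected to react in preference to C5, which is buttressed by two MOM ethers, by analogy with the halogenation of 2-hydroxy-4,6-dialkoxyaryl ketones.

Step 7
Reactants: 10 2-hydroxy-3-iodo-4,6-bis(methoxymethoxy)benzaldehyde
Product: 11 6-formyl-2-iodo-3,5-bis(methoxymethoxy)phenyl trifluoromethanesulfonate
Conditions: Tf2O, pyridine, CH2Cl2, −20 to 0 °C
Reagents that add atoms: trifluoromethanesulfonic anhydride, O=S(=O)(OS(=O)(=O)C(F)(F)F)C(F)(F)F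
Why: O-Sulfonylation of the only free hydroxyl, the one flanked by C–I and C–CHO, which places the leaving group on the future C8a without any selectivity issue.

Step 8
Reactants: 7 (3S)-3-(iodomethyl)-2,6-dimethylhepta-1,6-diene; 11 6-formyl-2-iodo-3,5-bis(methoxymethoxy)phenyl trifluoromethanesulfonate
Product: 13 6-formyl-3,5-bis(methoxymethoxy)-2-[(2R)-chain]phenyl trifluoromethanesulfonate, via alkylzinc iodide 12 (not isolated)
Conditions: 7, Zn dust, LiCl, THF, 40 °C; then 11, PdCl2(dppf) (5 mol %), THF, rt to 40 °C
Reagents that add atoms: none
Why: Negishi cross-coupling: zinc inserts into the primary C–I bond and the alkylzinc iodide (1.2 equiv) transmetalates to the arylpalladium iodide formed at C–I, which is far more reactive than the hindered C–OTf. The wide-bite-angle ligand dppf favours reductive elimination over beta-hydride elimination, and organozinc halides tolerate the aldehyde, the triflate and the acetals; the stereocentre is beta to zinc and not involved.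

Step 9
Reactants: 14 4'-hydroxyacetophenone
Product: 15 4'-(methoxymethoxy)acetophenone
Conditions: MOMCl, i-Pr2NEt, CH2Cl2, 0 °C to rt
Reagents that add atoms: chloromethyl methyl ether, COCCl
Why: Williamson-type O-alkylation of the phenol, which must be masked before enolate formation and is released with the other MOM ethers in the last step.

Step 10
Reactants: 15 4'-(methoxymethoxy)acetophenone; 13 6-formyl-3,5-bis(methoxymethoxy)-2-[(2R)-chain]phenyl trifluoromethanesulfonate
Product: 17 2-{(1RS)-1-hydroxy-3-[4-(methoxymethoxy)phenyl]-3-oxopropyl}-3,5-bis(methoxymethoxy)-6-[(2R)-chain]phenyl trifluoromethanesulfonate, via lithium enolate 16 (not isolated)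
Conditions: 15, LiN(i-Pr)2, THF, −78 °C; then 13, −78 °C; AcOH quench at −78 °C
Reagents that add atoms: none
Why: Directed aldol addition of a preformed lithium enolate to a non-enolisable aldehyde; quenching cold prevents retro-aldol reaction, dehydration and attack of the aldolate on the neighbouring triflate. The new carbinol centre (future C4) forms without control, which is immaterial because it is oxidised in step 15.

Step 11
Reactants: 17 aldol adduct (both C4 epimers)
Product: 18 2-{(1RS)-1-(tert-butyldimethylsilyloxy)-3-[4-(methoxymethoxy)phenyl]-3-oxopropyl}-3,5-bis(methoxymethoxy)-6-[(2R)-chain]phenyl trifluoromethanesulfonate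
Conditions: TBSOTf, 2,6-lutidine, CH2Cl2, −78 to 0 °C
Reagents that add atoms: tert-butyldimethylsilyl trifluoromethanesulfonate, CC(C)(C)[Si](C)(C)OS(=O)(=O)C(F)(F)F
Why: Silylation of a hindered secondary alcohol with a silyl triflate and a non-nucleophilic base; the silyl ether blocks dehydration of the aldol and removes the benzylic hydroxyl ortho to the triflate before the palladium step.

Step 12
Reactants: 18 silylated aldol (both C4 epimers)
Product: 19 2-{(1RS,3S)-1-(tert-butyldimethylsilyloxy)-3-hydroxy-3-[4-(methoxymethoxy)phenyl]propyl}-3,5-bis(methoxymethoxy)-6-[(2R)-chain]phenyl trifluoromethanesulfonate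
Conditions: RuCl[(S,S)-TsDPEN](p-cymene) (2 mol %), HCO2H/Et3N (1:1), EtOAc, 30 °C
Reagents that add atoms: none
Why: Noyori–Ikariya asymmetric transfer hydrogenation of an unhindered aryl alkyl ketone; the (S,S)-catalyst should deliver hydride to the Re face through the six-membered outer-sphere transition state, stabilised by the CH–π contact between p-cymene and ring B, giving the S carbinol (future C2) under catalyst control in both C4 epimers. The near-neutral formate mixture spares the acetals, the silyl ether, the triflate and the alkenes.

Step 13
Reactants: 19 (3S)-alcohol bearing the C8a triflate (both C4 epimers)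
Product: 20 (2S,4RS)-4-(tert-butyldimethylsilyloxy)-5,7-bis(methoxymethoxy)-2-[4-(methoxymethoxy)phenyl]-8-[(2R)-chain]chromane
Conditions: Pd(OAc)2 (5 mol %), RockPhos [2-(di-tert-butylphosphino)-3-methoxy-6-methyl-2',4',6'-triisopropylbiphenyl] (7.5 mol %), Cs2CO3, toluene, 80 °C
Reagents that add atoms: none
Why: Zerovalent palladium, formed in situ from Pd(OAc)2 and the phosphine, inserts into the C8a–OTf bond; the C2 hydroxyl is deprotonated by Cs2CO3 at the metal to give a seven-membered aryl(alkoxo) complex of divalent palladium, and C–O reductive elimination forms O1–C8a. The closest known reaction type is the palladium-catalysed intramolecular etherification of secondary alcohols with aryl halides and triflates that gives chromans. Ring C closes as a six-membered ring by bond formation at the aryl carbon (formally 6-exo at C8a, leaving group exocyclic); no other ring size is possible, since the C4 oxygen is silylated and could in any case only close a four-membered ring. No stereocentre is created: the C2–O bond is never broken, so the S configuration from step 12 is retained, and the uncontrolled C4 centre is a spectator. The step needs reductive elimination to outrun beta-hydride elimination of the palladium alkoxide and oxidative addition to outrun base-induced S–O cleavage of the triflate; the bulky di-tert-butyl biaryl phosphine enforces a monoligated, crowded metal centre that accelerates C–O reductive elimination, the two ortho substituents add to that crowding, and the weak, insoluble carbonate keeps the concentration of free alkoxide low. Silylation of the C4 hydroxyl removes the one group that could chelate the aryl–palladium bond in a five-membered ring, reduce it by internal hydride transfer or take up the triflyl group.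

Step 14
Reactants: 20 4-O-silyl flavan (both C4 epimers)
Product: 21 (2S,4RS)-5,7-bis(methoxymethoxy)-2-[4-(methoxymethoxy)phenyl]-8-[(2R)-chain]chroman-4-ol
Conditions: Bu4NF, THF, 0 °C to rt
Reagents that add atoms: none
Why: Fluoride-induced desilylation driven by Si–F bond formation; the flavan has no carbonyl group, so the basic fluoride cannot open ring C, and aryl MOM ethers are inert.

Step 15
Reactants: 21 flavan-4-ol (both C4 epimers)
Product: 22 (2S)-5,7-bis(methoxymethoxy)-2-[4-(methoxymethoxy)phenyl]-8-[(2R)-chain]chroman-4-one
Conditions: Dess–Martin periodinane, CH2Cl2, 0 °C to rt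
Reagents that add atoms: none
Why: Dess–Martin oxidation of the benzylic secondary alcohol; both C4 epimers give the same ketone, the alkenes are inert, and no base is present that could open the flavanone to a chalcone and racemise C2.

Step 16
Reactants: 22 (2S)-tris-MOM flavanone
Product: 23 remangiflavanone A
Conditions: 3 M aq. HCl, MeOH, 40 °C
Reagents that add atoms: none
Why: Acid-catalysed acetal exchange with methanol removes the three MOM ethers, the C5 ether peri to the carbonyl fastest; dilute acid at moderate temperature is the standard last step for MOM-protected prenylated flavanones and should leave the isopropenyl groups and C2 untouched.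

## Compound list

1 | (4R)-1-methyl-4-(prop-1-en-2-yl)-7-oxabicyclo[4.1.0]heptane, (+)-limonene 1,2-oxide, cis/trans mixture | CC12CC[C@H](CC1O2)C(C)=C | starting material
2 | (4R)-1-methyl-4-(prop-1-en-2-yl)cyclohexane-1,2-diol (not isolated) | CC1(O)CC[C@H](CC1O)C(C)=C | intermediate
3 | (3R)-6-oxo-3-(prop-1-en-2-yl)heptanal | CC(=O)CC[C@H](CC=O)C(C)=C | intermediate
4 | (3R)-6-oxo-3-(prop-1-en-2-yl)heptanoic acid | CC(=O)CC[C@H](CC(=O)O)C(C)=C | intermediate
5 | (3R)-6-methyl-3-(prop-1-en-2-yl)hept-6-enoic acid | C=C(C)CC[C@H](CC(=O)O)C(C)=C | intermediate
6 | 2-thioxopyridin-1(2H)-yl (3R)-6-methyl-3-(prop-1-en-2-yl)hept-6-enoate (not isolated) | C=C(C)CC[C@H](CC(=O)ON1C=CC=CC1=S)C(C)=C | intermediate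
7 | (3S)-3-(iodomethyl)-2,6-dimethylhepta-1,6-diene | C=C(C)CC[C@H](CI)C(C)=C | intermediate
8 | 2,4,6-trihydroxybenzaldehyde | O=Cc1c(O)cc(O)cc1O | starting material
9 | 2-hydroxy-4,6-bis(methoxymethoxy)benzaldehyde | COCOc1cc(O)c(C=O)c(OCOC)c1 | intermediate
10 | 2-hydroxy-3-iodo-4,6-bis(methoxymethoxy)benzaldehyde | COCOc1cc(OCOC)c(I)c(O)c1C=O | intermediate
11 | 6-formyl-2-iodo-3,5-bis(methoxymethoxy)phenyl trifluoromethanesulfonate | COCOc1cc(OCOC)c(I)c(OS(=O)(=O)C(F)(F)F)c1C=O | intermediate
12 | iodo[(2S)-5-methyl-2-(prop-1-en-2-yl)hex-5-en-1-yl]zinc (not isolated) | C=C(C)CC[C@H](C[Zn]I)C(C)=C | intermediate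
13 | 6-formyl-3,5-bis(methoxymethoxy)-2-[(2R)-5-methyl-2-(prop-1-en-2-yl)hex-5-en-1-yl]phenyl trifluoromethanesulfonate | C=C(C)CC[C@H](Cc1c(OCOC)cc(OCOC)c(C=O)c1OS(=O)(=O)C(F)(F)F)C(=C)C | intermediate
14 | 1-(4-hydroxyphenyl)ethan-1-one | CC(=O)c1ccc(O)cc1 | starting material
15 | 1-[4-(methoxymethoxy)phenyl]ethan-1-one | CC(=O)c1ccc(OCOC)cc1 | intermediate
16 | lithium 1-[4-(methoxymethoxy)phenyl]ethen-1-olate (not isolated) | C=C(O[Li])c1ccc(OCOC)cc1 | intermediate
17 | 2-{(1RS)-1-hydroxy-3-[4-(methoxymethoxy)phenyl]-3-oxopropyl}-3,5-bis(methoxymethoxy)-6-[(2R)-5-methyl-2-(prop-1-en-2-yl)hex-5-en-1-yl]phenyl trifluoromethanesulfonate (both C4 epimers) | C=C(C)CC[C@H](Cc1c(OCOC)cc(OCOC)c(C(O)CC(=O)c2ccc(OCOC)cc2)c1OS(=O)(=O)C(F)(F)F)C(=C)C | intermediate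
18 | 2-{(1RS)-1-(tert-butyldimethylsilyloxy)-3-[4-(methoxymethoxy)phenyl]-3-oxopropyl}-3,5-bis(methoxymethoxy)-6-[(2R)-5-methyl-2-(prop-1-en-2-yl)hex-5-en-1-yl]phenyl trifluoromethanesulfonate (both C4 epimers) | C=C(C)CC[C@H](Cc1c(OCOC)cc(OCOC)c(C(O[Si](C)(C)C(C)(C)C)CC(=O)c2ccc(OCOC)cc2)c1OS(=O)(=O)C(F)(F)F)C(=C)C | intermediate
19 | 2-{(1RS,3S)-1-(tert-butyldimethylsilyloxy)-3-hydroxy-3-[4-(methoxymethoxy)phenyl]propyl}-3,5-bis(methoxymethoxy)-6-[(2R)-5-methyl-2-(prop-1-en-2-yl)hex-5-en-1-yl]phenyl trifluoromethanesulfonate (flavanone numbering 2S, both C4 epimers) | C=C(C)CC[C@H](Cc1c(OCOC)cc(OCOC)c(C(O[Si](C)(C)C(C)(C)C)C[C@H](O)c2ccc(OCOC)cc2)c1OS(=O)(=O)C(F)(F)F)C(=C)C | intermediate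
20 | (2S,4RS)-4-(tert-butyldimethylsilyloxy)-5,7-bis(methoxymethoxy)-2-[4-(methoxymethoxy)phenyl]-8-[(2R)-5-methyl-2-(prop-1-en-2-yl)hex-5-en-1-yl]chromane | C=C(C)CC[C@H](Cc1c(OCOC)cc(OCOC)c2c1O[C@H](c1ccc(OCOC)cc1)CC2O[Si](C)(C)C(C)(C)C)C(=C)C | intermediate
21 | (2S,4RS)-5,7-bis(methoxymethoxy)-2-[4-(methoxymethoxy)phenyl]-8-[(2R)-5-methyl-2-(prop-1-en-2-yl)hex-5-en-1-yl]chroman-4-ol | C=C(C)CC[C@H](Cc1c(OCOC)cc(OCOC)c2c1O[C@H](c1ccc(OCOC)cc1)CC2O)C(=C)C | intermediate
22 | (2S)-5,7-bis(methoxymethoxy)-2-[4-(methoxymethoxy)phenyl]-8-[(2R)-5-methyl-2-(prop-1-en-2-yl)hex-5-en-1-yl]chroman-4-one | C=C(C)CC[C@H](Cc1c(OCOC)cc(OCOC)c2c1O[C@H](c1ccc(OCOC)cc1)CC2=O)C(=C)C | intermediate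
23 | remangiflavanone A, (2S)-5,7-dihydroxy-2-(4-hydroxyphenyl)-8-[(2R)-5-methyl-2-(prop-1-en-2-yl)hex-5-en-1-yl]chroman-4-one | C=C(C)CC[C@H](Cc1c(O)cc(O)c2c1O[C@H](c1ccc(O)cc1)CC2=O)C(=C)C | target

## Step count and least certain steps

Total step count: 16. Longest linear sequence: 12 steps (steps 1 to 4, 8 and 10 to 16, from 1).

Step 13 (key step). The most likely failure is slow oxidative addition into the hindered, electron-rich C–OTf bond, so that base-induced S–O cleavage of the triflate gains ground. Beta-hydride elimination of the palladium alkoxide, which would oxidise C2 and reduce the aryl–palladium bond, and base-induced migration of the silyl group from O4 to O2 are the other two risks. The fallback sets out from 18 and rejoins the route at 20, and replaces the metal-catalysed O1–C8a closure by an O1–C2 closure with inversion. 18 would be reduced with the enantiomeric catalyst RuCl[(R,R)-TsDPEN](p-cymene) to the (3R)-configured alcohol F1. The aryl triflate of F1 would be cleaved with Et4NOH in dioxane to give the phenol F2. An intramolecular Mitsunobu etherification (PPh3, DIAD, THF, 0 °C) would then displace the activated C2 hydroxyl by the phenol oxygen with inversion, giving 20 with the 2S configuration. The weak point of this fallback is partial ionisation at the electron-rich benzylic carbon, which is why it is not the first choice.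

Step 4. The most likely failure is an inefficient radical chain: capture of the primary radical by the thiocarbonyl group of 6 instead of by iodoform, and, if iodine transfer is slower than assumed, cyclisation of the radical onto the 5-methylhex-5-enyl alkene. The fallback sets out from 4 and rejoins at 7, and moves the decarboxylation ahead of the methylenation so that the radical has no distal alkene. Keto acid 4 would be converted through the thiohydroxamate ester F3 (not isolated) into the keto iodide F4 under the conditions of step 4. F4 would then be methylenated under non-basic conditions with Cp2TiMe2 (Petasis methylenation, toluene, 65 °C), which tolerates the primary iodide, to give 7.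

Step 6. The most likely failure is poor regioselectivity, with iodination at C5 between the two MOM ethers, or double iodination. The fallback sets out from 8 and rejoins at 10, and removes the regiochemical question from the C–I bond formation. 8, in which C3 and C5 are equivalent, would be mono-iodinated (NIS, 1 equiv) to 2,4,6-trihydroxy-3-iodobenzaldehyde F5. Two MOM groups would then be placed on the para hydroxyl and on the ortho hydroxyl remote from iodine, leaving the hydroxyl between CHO and iodine free because it is both chelated and the most hindered.

Step 8. The most likely failures are loss of chemoselectivity once the iodide is consumed (oxidative addition into the aldehyde-activated C–OTf bond), beta-hydride elimination from the alkylpalladium intermediate, and slow addition of 12 to the aldehyde. The fallback sets out from 10 (with 12) and rejoins at 13, and couples before the triflate exists. 10 would be deprotonated with NaH and coupled as its phenoxide with 12 and PdCl2(dppf) to the chain-bearing salicylaldehyde F6. F6 would then be triflated with Tf2O and pyridine as in step 7 to give 13.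

Step 16. The most likely failure is acid-mediated Markovnikov addition to an isopropenyl group, in particular cyclisation of the freed C7 hydroxyl onto the proximal isopropenyl group, or slow acid-promoted opening and reclosure of ring C that erodes C2. The fallback sets out from 22 and rejoins at 23, and replaces Brønsted-acid hydrolysis by silyl transfer. Treatment with TMSOTf and 2,2'-bipyridyl in CH3CN at 0 °C would exchange each aryl MOM ether for a trimethylsilyl ether, giving the tris(trimethylsilyl) ether F7. F7 would then be hydrolysed with water at neutral pH to 23.

## Further compounds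

F1 | step 13 | 2-{(1RS,3R)-1-(tert-butyldimethylsilyloxy)-3-hydroxy-3-[4-(methoxymethoxy)phenyl]propyl}-3,5-bis(methoxymethoxy)-6-[(2R)-5-methyl-2-(prop-1-en-2-yl)hex-5-en-1-yl]phenyl trifluoromethanesulfonate | C=C(C)CC[C@H](Cc1c(OCOC)cc(OCOC)c(C(O[Si](C)(C)C(C)(C)C)C[C@@H](O)c2ccc(OCOC)cc2)c1OS(=O)(=O)C(F)(F)F)C(=C)C
F2 | step 13 | 2-{(1RS,3R)-1-(tert-butyldimethylsilyloxy)-3-hydroxy-3-[4-(methoxymethoxy)phenyl]propyl}-3,5-bis(methoxymethoxy)-6-[(2R)-5-methyl-2-(prop-1-en-2-yl)hex-5-en-1-yl]phenol | C=C(C)CC[C@H](Cc1c(OCOC)cc(OCOC)c(C(O[Si](C)(C)C(C)(C)C)C[C@@H](O)c2ccc(OCOC)cc2)c1O)C(=C)C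
F3 | step 4 | 2-thioxopyridin-1(2H)-yl (3R)-6-oxo-3-(prop-1-en-2-yl)heptanoate | CC(=O)CC[C@H](CC(=O)ON1C=CC=CC1=S)C(C)=C
F4 | step 4 | (5S)-5-(iodomethyl)-6-methylhept-6-en-2-one | CC(=O)CC[C@H](CI)C(C)=C
F5 | step 6 | 2,4,6-trihydroxy-3-iodobenzaldehyde | O=Cc1c(O)cc(O)c(I)c1O
F6 | step 8 | 2-hydroxy-4,6-bis(methoxymethoxy)-3-[(2R)-5-methyl-2-(prop-1-en-2-yl)hex-5-en-1-yl]benzaldehyde | C=C(C)CC[C@H](Cc1c(OCOC)cc(OCOC)c(C=O)c1O)C(=C)C
F7 | step 16 | (2S)-8-[(2R)-5-methyl-2-(prop-1-en-2-yl)hex-5-en-1-yl]-5,7-bis(trimethylsilyloxy)-2-[4-(trimethylsilyloxy)phenyl]chroman-4-one | C=C(C)CC[C@H](Cc1c(O[Si](C)(C)C)cc(O[Si](C)(C)C)c2c1O[C@H](c1ccc(O[Si](C)(C)C)cc1)CC2=O)C(=C)C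
A1 | alternative 1 | (R)-5,7-bis(methoxymethoxy)-3-(3-methylbut-3-enyl)chroman-2-one | C=C(C)CC[C@@H]1Cc2c(OCOC)cc(OCOC)cc2OC1=O
A2 | alternative 1 | (4S)-4-benzyl-3-(5-methylhex-5-enoyl)-1,3-oxazolidin-2-one | C=C(C)CCCC(=O)N1[C@@H](Cc2ccccc2)COC1=O
A3 | alternative 1 | tert-butyl 2-(hydroxymethyl)-3,5-bis(methoxymethoxy)phenyl carbonate | CC(C)(C)OC(=O)Oc1cc(OCOC)cc(OCOC)c1CO
A4 | alternative 1 | 3,5-bis(methoxymethoxy)-6-methylidenecyclohexa-2,4-dien-1-one | C=C1C(=O)C=C(OCOC)C=C1OCOC
A5 | alternative 2 | 2-[(2R)-5-methyl-2-(prop-1-en-2-yl)hex-5-en-1-yl]-5-ethoxy-3-(triisopropylsilyloxy)phenol | C=C(C)CC[C@H](Cc1c(O[Si](C(C)C)(C(C)C)C(C)C)cc(OCC)cc1O)C(=C)C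
A6 | alternative 2 | triisopropyl{[(4R)-7-methyl-4-(prop-1-en-2-yl)oct-7-en-1-yn-1-yl]oxy}silane | C=C(C)CC[C@H](CC#CO[Si](C(C)C)(C(C)C)C(C)C)C(=C)C
A7 | alternative 2 | 3-ethoxycyclobut-2-en-1-one | CCOC1=CC(=O)C1
A8 | alternative 3 | (2S)-4'-acetoxy-5-ethoxy-7-(triisopropylsilyloxy)-8-[(2R)-5-methyl-2-(prop-1-en-2-yl)hex-5-en-1-yl]flavanone | C=C(C)CC[C@H](Cc1c(O[Si](C(C)C)(C(C)C)C(C)C)cc(OCC)c2c1O[C@H](c1ccc(OC(C)=O)cc1)CC2=O)C(=C)C
A9 | alternative 3 | (3S)-3-(4-acetoxyphenyl)-3-{5-ethoxy-2-[(2R)-5-methyl-2-(prop-1-en-2-yl)hex-5-en-1-yl]-3-(triisopropylsilyloxy)phenoxy}propanoic acid | C=C(C)CC[C@H](Cc1c(O[Si](C(C)C)(C(C)C)C(C)C)cc(OCC)cc1O[C@H](c1ccc(OC(C)=O)cc1)CC(=O)O)C(=C)C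
A10 | alternative 3 | (3S)-3-(4-acetoxyphenyl)-3-{5-ethoxy-2-[(2R)-5-methyl-2-(prop-1-en-2-yl)hex-5-en-1-yl]-3-(triisopropylsilyloxy)phenoxy}propanoyl chloride | C=C(C)CC[C@H](Cc1c(O[Si](C(C)C)(C(C)C)C(C)C)cc(OCC)cc1O[C@H](c1ccc(OC(C)=O)cc1)CC(Cl)=O)C(=C)C
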